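The readings are calculated for substances that don't exist; the scatter is artificial.

Slowness is the thing to reckon with in the cold flask, autumn: how far does J get in the time it is given?

| flask | J | D | temperature | remark | time |
|---|---|---|---|---|---|
| delta | 0.0050 M | 0.02 mol% | 12 °C | run made earlier |  |
| epsilon | 0.0075 M | 0.02 mol% | 37 °C | run made earlier |  |
| spring | 0.010 M | 0.02 mol% | 37 °C |  | 15 h |
| autumn | 0.010 M | 0.02 mol% | 17 °C |  | 15 h |
| midnight | 0.010 M | 0.02 mol% |  | at 57 °C until 3.0 h, from then on at 17 °C | 15 h |
| dawn | 0.010 M | 0.02 mol% | 57 °C |  | 15 h |

- delta (time / h: L / %): 5.00: 5.0; 10.0: 9.2; 30.0: 23.4; 72.0: 41.1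
- epsilon (time / h: L / %): 1.33: 20.5; 3.00: 41.1; 8.00: 63.0; 20.0: 61.4

(scatter of a reading: 0.5 percentage points)

- what was read earlier has a scatter of 0.5 percentage points, one standard deviation
- a reading or a percentage of L counts all its forms, free or not

1. the best flask by amount of L, in percent of the J charged; "all alike" if 1.5 percentage points covers them all (spring / autumn / midnight / dawn / all alike)
2. amount of L at the end, in percent of the J charged, spring
3. amount of L at the end, in percent of the J charged, autumn
4. amount of L at the end, in percent of the J charged, midnight
5. amount of L at the end, in percent of the J charged, dawn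

We reckon with a pseudo-first-order constant k: the logarithm of J charged over J left, divided by the time, taking every J gone as L. The loading of D on J is 0.02 mol% in each flask. The first readings give 0.0103 /h in delta at 12 °C and 0.172 /h in epsilon at 37 °C. A straight line in ln k against temperature then gives 0.0180 /h at 17 °C. This is the cold constant, our estimate of the mean fractional rate of loss of J in autumn, and we carry it. But delta and epsilon differ in cJ as well as in temperature, and both lie below the 0.010 M of autumn, so the line may hold a dependence on cJ that these two runs do not separate.

Now autumn in slow motion. On the cold constant, we reckon that L grows from the first instants by 0.0180 /h of the J present, and at that pace J takes 38.4 h to lose half of its charge, which is longer than the 15 h allowed. By 7.50 h we reckon 12.6 % of L. The middle of the curve may bend: delta's mean k up to 30.0 h reads 0.00889 /h, less than its first value. At the end we reckon 23.7 % of L. That is below the 63.0 % at which the readings of epsilon stopped rising and the 41.1 % of the last reading of delta, so we expect no stop in autumn.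

The forecast calls autumn “kinetically limited” and gives 58 % for spring, 23 % for autumn (range 19 % to 27 %), 52 % for midnight and 70 % for dawn, with dawn best, and our autumn figure stands above its own.

The flasks give 63.1 % in spring, 31.6 % in autumn, 68.0 % in midnight and 72.4 % in dawn, so dawn is best.

    D → Q (k = 6.16 × 10⁻⁷ /s, Ea = 246 kJ/mol)
    L + D ⇌ X + D, rate k2*[D]*[L] forward; the back reaction follows from the equilibrium constant (K = 2.30, k = 3.53 /M/s, Ea = 57.0 kJ/mol, ΔH = −15.0 kJ/mol)
    Z ⇌ L, rate k3*(cs3 - [L]) while solid is left; crystals form when [L] > cs3 (solubility = 7.70 mM, k = 0.00456 /s)
    G ⇌ D + L (K = 0.0100 M, k = 0.424 /s, Ea = 67.0 kJ/mol, ΔH = −7.00 kJ/mol)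
    J + D ⇌ G (K = 253 /M, k = 371 /M/s, Ea = 45.0 kJ/mol, ΔH = 25.0 kJ/mol)
    (constants at 37 °C)

Autumn ends above our reckoning, and read back, its own k is 0.0253 /h, which is 1.41 times the cold constant. The neighbouring flask is the same charge at the same temperature, read at 10 h. The cold constant gives 16.5 % of L there, and the constant read back from autumn gives 22.4 %. That neighbour holds 23.2 % of L, with 76 % of the charged J still there, unbound.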